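**Plan**
1. Retrosynthesis: remove the C19 acetate and the silyl ethers, cut C12–C13 (butenolide from 4-bromofuran-2(5H)-one), then contract ring B. Its homoallylic alcohol unit C6(OH)–C7H2–C8(CH3)=C9 is the retron of a 2-vinylcyclobutanol: cyclobutane C5–C6–C9–C10 with an isopropenyl group (C7, C8, C17) on C9.
2. The cyclobutanone is cut to dichloroketene and the ring A alkene C5=C10. C9 is dressed by aldol/dehydration with acetone and by deconjugative alkylation (C11, C12).
3. Forward order: ring A (desymmetrizing aldol of a prochiral 2,6-dione, anti conjugate addition of a hydroxymethyl equivalent, enol triflate to methyl), then the four-membered ring, then its alkoxide-driven enlargement to ring B, then the butenolide.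
4. Stereochemistry: C2 from the aminocatalytic desymmetrization; C4 by cuprate addition anti to the C2 silyl ether; C5 and C10 (cis fusion) by suprafacial ketene addition anti to the axial CH2OTBS group; C6 by hydride attack on the C6 ketone from the convex face.

Key step: step 14

Locants are the labdane locants of the target (ring A = C1–C5, C10; ring B = C5–C10; C17 on C8, C18/C19 on C4, C20 on C10); β is the face of C20. TBDPS = tert-butyldiphenylsilyl, TBS = tert-butyldimethylsilyl.

Assumption: the stereodescriptors are taken at face value, i.e. a cis-fused decalin with C5–H, C20 and C19 on the β-face and the C2 and C6 hydroxyls and C18 on the α-face; the sense of induction in step 3 is assumed to follow that of 4-alkyl diones, the quinidine-derived pseudoenantiomer of the catalyst being used otherwise.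

Step 1
Reactants: 1 hepta-1,6-dien-4-ol
Product: 2 tert-butyl(hepta-1,6-dien-4-yloxy)diphenylsilane
Conditions: TBDPSCl, imidazole, DMF, rt
Reagents that add atoms: tert-butyl(chloro)diphenylsilane, CC(C)(C)[Si](Cl)(c1ccccc1)c1ccccc1
Why: Routine silylation of a secondary alcohol; the bulky ether later steers step 4 and outlasts the primary silyl ether at the end.

Step 2
Reactants: 2 tert-butyl(hepta-1,6-dien-4-yloxy)diphenylsilane
Product: 3 4-[(tert-butyldiphenylsilyl)oxy]heptane-2,6-dione
Conditions: PdCl2 (10 mol%), CuCl, O2 (1 atm), DMF/H2O 7:1, rt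
Reagents that add atoms: water, O (the ketone oxygens; O2 is the terminal oxidant)
Why: Twofold Tsuji–Wacker oxidation of the terminal alkenes with Markovnikov regiochemistry should give the prochiral diketone, whose two acetonyl arms are enantiotopic.

Step 3
Reactants: 3 4-[(tert-butyldiphenylsilyl)oxy]heptane-2,6-dione
Product: 5 (S)-5-[(tert-butyldiphenylsilyl)oxy]-3-methylcyclohex-2-en-1-one, via aldol adduct 4 (not isolated)
Conditions: 9-amino-9-deoxy-epi-quinine (20 mol%), AcOH (60 mol%), toluene, −15 °C to rt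
Reagents that add atoms: none
Why: Primary-amine (enamine) catalysed intramolecular aldol condensation of 4-substituted heptane-2,6-diones is a known desymmetrization; the catalyst's choice between the enantiotopic ketones fixes C2, and dehydration removes the carbinol centre.

Step 4
Reactants: 5 (S)-5-[(tert-butyldiphenylsilyl)oxy]-3-methylcyclohex-2-en-1-one
Product: 8 enol triflate (C10–OTf; C5=C10; C4 α-CH3 and β-CH2SiMe2(OiPr); C2 α-OTBDPS), via trimethylsilyl enol ether 6 (not isolated), via potassium enolate 7 (not isolated)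
Conditions: (iPrO)Me2SiCH2MgCl (from the chloride and Mg), CuI (10 mol%), TMSCl, THF, −78 to −30 °C; then KOtBu, THF, −78 °C; PhNTf2
Reagents that add atoms: (isopropoxydimethylsilyl)methylmagnesium chloride, CC(C)O[Si](C)(C)C[Mg]Cl; N-phenylbis(trifluoromethanesulfonimide), O=S(=O)(N(c1ccccc1)S(=O)(=O)C(F)(F)F)C(F)(F)F; chlorotrimethylsilane, C[Si](C)(C)Cl (in 6 only); potassium tert-butoxide, CC(C)(C)[O-].[K+] (potassium in 7 only)
Why: Copper-catalysed conjugate addition of the silylmethyl Grignard reagent (a hydroxymethyl anion equivalent) should occur axially and anti to the C2 silyloxy group, creating the C4 quaternary centre with methyl cis to the oxygen; the regiodefined enolate is carried through its silyl ether into the C10 enol triflate.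

Step 5
Reactants: 8 enol triflate with the CH2SiMe2(OiPr) group
Product: 9 enol triflate with free C19 hydroxyl (CH2OH trans to OTBDPS)
Conditions: 30% H2O2, KF, KHCO3, THF/MeOH, rt
Reagents that add atoms: hydrogen peroxide, OO
Why: Tamao oxidation replaces the alkoxysilyl group by hydroxyl under nucleophilic peroxide conditions that should leave the enol triflate and the TBDPS ether alone.

Step 6
Reactants: 9 enol triflate with free C19 hydroxyl
Product: 10 C19 TBS ether of the enol triflate
Conditions: TBSCl, imidazole, DMF, rt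
Reagents that add atoms: tert-butyl(chloro)dimethylsilane, CC(C)(C)[Si](C)(C)Cl
Why: Routine silylation of the neopentyl primary alcohol gives an ether that can later be cleaved in the presence of the secondary TBDPS ether.

Step 7
Reactants: 10 C19 TBS ether of the enol triflate
Product: 11 ring A alkene (C5=C10 with C20 on C10; C4 α-CH3 and β-CH2OTBS; C2 α-OTBDPS)
Conditions: MeMgBr, Fe(acac)3 (5 mol%), THF/NMP, −30 °C
Reagents that add atoms: methylmagnesium bromide, C[Mg]Br
Why: Iron-catalysed Kumada-type coupling of alkenyl triflates with methylmagnesium bromide is fast at low temperature and places C20 on C10 with the double bond fixed at C5=C10.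

Step 8
Reactants: 11 ring A alkene
Product: 12 cis-fused dichlorocyclobutanone (C9 Cl2; C6 ketone; four-membered ring on the α-face)
Conditions: Cl3CCOCl, Zn–Cu couple, POCl3, Et2O, rt (ultrasound)
Reagents that add atoms: trichloroacetyl chloride, ClC(=O)C(Cl)(Cl)Cl (delivered as dichloroketene, ClC(Cl)=C=O)
Why: Dichloroketene undergoes [2+2] cycloaddition with unactivated trisubstituted alkenes, suprafacially on the alkene (cis fusion) and with the carbonyl carbon on the less substituted C5; it should attack the face opposite the pseudo-axial CH2OTBS group of the half-chair in which OTBDPS and the C4 methyl are equatorial, which sets C5 and C10.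

Step 9
Reactants: 12 cis-fused dichlorocyclobutanone
Product: 13 cis-fused cyclobutanone (C9 H2)
Conditions: Zn dust, NH4Cl, MeOH, rt
Reagents that add atoms: none
Why: Zinc reduction of α,α-dichlorocyclobutanones to the parent ketones is standard and mild toward silyl ethers.

Step 10
Reactants: 13 cis-fused cyclobutanone
Product: 14 aldol adduct carrying a 2-hydroxypropan-2-yl group on C9
Conditions: LiN(iPr)2, THF, −78 °C; acetone, −78 °C
Reagents that add atoms: acetone, CC(C)=O
Why: Kinetic deprotonation should take place at the C9 methylene and not at the hindered ring-fusion C5–H, and the lithium enolate adds to acetone in a directed aldol reaction (the C9 configuration is lost in step 11).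

Step 11
Reactants: 14 aldol adduct
Product: 16 2-isopropylidenecyclobutanone (C9=C8 with C7 and C17 as methyls), via tertiary mesylate 15 (not isolated)
Conditions: MsCl, Et3N, DMAP (cat.), CH2Cl2, 0 °C; then DBU, rt
Reagents that add atoms: methanesulfonyl chloride, CS(=O)(=O)Cl (in 15 only)
Why: Mesylation of the tertiary aldol through sulfene and E1cB elimination via the ketone enolate should place the double bond in conjugation.

Step 12
Reactants: 16 2-isopropylidenecyclobutanone; 17 tert-butyl bromoacetate
Product: 19 cyclobutanone with quaternary C9 bearing isopropenyl (α) and CH2CO2tBu (β), via potassium dienolate 18 (not isolated)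
Conditions: KN(SiMe3)2 (0.95 equiv), THF, −78 to 0 °C; then BrCH2CO2tBu, −78 to 0 °C
Reagents that add atoms: potassium bis(trimethylsilyl)amide, C[Si](C)(C)[N-][Si](C)(C)C.[K+] (potassium in 18 only)
Why: In this deconjugative α-alkylation the extended dienolate, formed under equilibrating conditions, should react with the reactive α-bromo ester at C9 from the convex face, creating the quaternary carbon that carries the isopropenyl group and the C11–C12 unit (the C9 configuration is erased in step 14).

Step 13
Reactants: 19 cyclobutanone with quaternary C9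
Product: 20 2-vinylcyclobutanol diol (C6 α-OH; C9 isopropenyl and CH2CH2OH)
Conditions: LiAlH4, THF, 0 °C to rt
Reagents that add atoms: none
Why: LiAlH4 reduces the strained ketone from the convex face and the tert-butyl ester to the primary alcohol, which removes the acidic ester α-hydrogens before the anionic key step.

Step 14
Reactants: 20 2-vinylcyclobutanol diol
Product: 22 ring B diol (6β-OH; C12 OH; C8=C9), via ring-opened aldehyde allylpotassium 21 (not isolated)
Conditions: KH (3 equiv), 18-crown-6, THF, 0 to 40 °C; NH4Cl (aq)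
Reagents that add atoms: potassium hydride, [K+].[H-] (potassium in 21 only)
Why: Deprotonation gives the C6 potassium alkoxide, whose strained C6–C9 bond cleaves heterolytically to an aldehyde on C5 and a trisubstituted allylpotassium on C10 (21); the anion recloses through its unsubstituted terminus C7 onto the aldehyde carbon, a net [1,3] shift of C6 from C9 to C7 that enlarges the four-membered ring C5–C6–C9–C10 to the six-membered ring B and leaves C8=C9 tetrasubstituted. The closest known reaction type is the alkoxide-accelerated vinylcyclobutane-to-cyclohexene rearrangement of 2-vinylcyclobutanol salts. Ring B closes by 6-exo-trig addition of C7 to the C6 carbonyl. The only new stereocentre, C6, is controlled by the aldehyde rotamer in the reclosure and is expected with the alkoxide on the convex β-face; it is reset in steps 16 and 18, so either epimer serves. The step needs C7 attack to win over return at C9, which the strain-free six-membered alkoxide secures as the sink, and reclosure to outrun proton transfer from C5–H to the allyl anion, which the tight ion pair and the cis placement of both partners on ring A favour. The cis relation of C5 and C10 is kept because neither centre is touched.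

Step 15
Reactants: 22 ring B diol
Product: 23 C12 iodide with 6β-OH
Conditions: PPh3, I2, imidazole (premixed), CH2Cl2, 0 °C
Reagents that add atoms: iodine, II
Why: The Appel reaction is selective for the primary alcohol over the hindered secondary C6 hydroxyl, and premixing the reagents avoids free iodine at the tetrasubstituted alkene.

Step 16
Reactants: 23 C12 iodide with 6β-OH
Product: 24 C12 iodide with C6 ketone (β,γ-unsaturated)
Conditions: Dess–Martin periodinane, NaHCO3, CH2Cl2, rt
Reagents that add atoms: none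
Why: Buffered Dess–Martin oxidation should give the β,γ-unsaturated ketone without moving the double bond into conjugation, and it erases whatever C6 configuration step 14 delivered.

Step 17
Reactants: 24 C12 iodide with C6 ketone; 25 4-bromofuran-2(5H)-one
Product: 27 butenolide with C6 ketone, via alkylzinc iodide 26 (not isolated)
Conditions: Zn dust (activated), DMA, 40 °C; then 25, Pd(PPh3)4 (5 mol%), THF, 45 °C
Reagents that add atoms: zinc, [Zn] (in 26 only)
Why: Zinc insertion into the primary iodide and Negishi coupling with the β-bromobutenolide (an activated alkenyl bromide) form the C12–C13 bond and tolerate the ketone and the silyl ethers.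

Step 18
Reactants: 27 butenolide with C6 ketone
Product: 28 6α-alcohol (C19 OTBS; C2 OTBDPS)
Conditions: NaBH4, CeCl3·7H2O, MeOH, −78 °C
Reagents that add atoms: none
Why: Under Luche conditions hydride should reach the C6 ketone only from the convex β-face, the other being covered by ring A, which places the hydroxyl on the concave α-face; low temperature and CeCl3 protect the butenolide.

Step 19
Reactants: 28 6α-alcohol bis-silyl ether
Product: 29 C19 alcohol (C2 OTBDPS)
Conditions: HF·pyridine, pyridine, THF, 0 °C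
Reagents that add atoms: none
Why: Buffered HF·pyridine cleaves the primary TBS ether much faster than the secondary TBDPS ether.

Step 20
Reactants: 29 C19 alcohol
Product: 30 C19 acetate (C2 OTBDPS)
Conditions: Ac2O, pyridine, DMAP (cat.), CH2Cl2, 0 °C
Reagents that add atoms: acetic anhydride, CC(=O)OC(C)=O
Why: Acetylation of the primary C19 alcohol; the C6 hydroxyl is buried on the concave face and should not react.

Step 21
Reactants: 30 C19 acetate
Product: 31 CNP0201970.1
Conditions: HF·pyridine (excess), THF, rt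
Reagents that add atoms: none
Why: Fluoride-mediated removal of the last silyl ether under mildly acidic conditions that spare the acetate and the butenolide should give the target.

**Compound list**
1 | hepta-1,6-dien-4-ol | C=CCC(O)CC=C | starting material
2 | tert-butyl(hepta-1,6-dien-4-yloxy)diphenylsilane | C=CCC(O[Si](c1ccccc1)(c1ccccc1)C(C)(C)C)CC=C | intermediate
3 | 4-[(tert-butyldiphenylsilyl)oxy]heptane-2,6-dione | CC(=O)CC(O[Si](c1ccccc1)(c1ccccc1)C(C)(C)C)CC(C)=O | intermediate
4 | aldol adduct, (5S)-3-hydroxy-3-methyl-5-(TBDPS-oxy)cyclohexan-1-one (carbinol configuration open) | O=C1CC(C)(O)C[C@H](O[Si](c2ccccc2)(c2ccccc2)C(C)(C)C)C1 | intermediate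
5 | (S)-5-[(tert-butyldiphenylsilyl)oxy]-3-methylcyclohex-2-en-1-one | O=C1C=C(C)C[C@H](O[Si](c2ccccc2)(c2ccccc2)C(C)(C)C)C1 | intermediate
6 | trimethylsilyl enol ether of the conjugate adduct (CH2Si trans to OTBDPS) | CC(C)O[Si](C)(C)C[C@@]1(C)C[C@H](O[Si](c2ccccc2)(c2ccccc2)C(C)(C)C)CC(O[Si](C)(C)C)=C1 | intermediate
7 | potassium enolate of the conjugate adduct | CC(C)O[Si](C)(C)C[C@@]1(C)C[C@H](O[Si](c2ccccc2)(c2ccccc2)C(C)(C)C)CC([O-])=C1.[K+] | intermediate
8 | enol triflate with CH2SiMe2(OiPr) on C4 (trans to OTBDPS) | CC(C)O[Si](C)(C)C[C@@]1(C)C[C@H](O[Si](c2ccccc2)(c2ccccc2)C(C)(C)C)CC(OS(=O)(=O)C(F)(F)F)=C1 | intermediate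
9 | enol triflate with free C19 hydroxyl | OC[C@@]1(C)C[C@H](O[Si](c2ccccc2)(c2ccccc2)C(C)(C)C)CC(OS(=O)(=O)C(F)(F)F)=C1 | intermediate
10 | enol triflate with C19 OTBS | CC(C)(C)[Si](C)(C)OC[C@@]1(C)C[C@H](O[Si](c2ccccc2)(c2ccccc2)C(C)(C)C)CC(OS(=O)(=O)C(F)(F)F)=C1 | intermediate
11 | ring A alkene, 1,3-dimethyl-3-(TBSO-methyl)-5-(TBDPS-oxy)cyclohex-1-ene (CH2OTBS trans, C-methyl cis to OTBDPS) | CC(C)(C)[Si](C)(C)OC[C@@]1(C)C[C@H](O[Si](c2ccccc2)(c2ccccc2)C(C)(C)C)CC(C)=C1 | intermediate
12 | cis-fused dichlorocyclobutanone (C9 Cl2, C6 ketone) | CC(C)(C)[Si](C)(C)OC[C@@]1(C)C[C@H](O[Si](c3ccccc3)(c3ccccc3)C(C)(C)C)C[C@]2(C)C(Cl)(Cl)C(=O)[C@H]12 | intermediate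
13 | cis-fused cyclobutanone (C9 H2) | CC(C)(C)[Si](C)(C)OC[C@@]1(C)C[C@H](O[Si](c3ccccc3)(c3ccccc3)C(C)(C)C)C[C@]2(C)CC(=O)[C@H]12 | intermediate
14 | C9 (2-hydroxypropan-2-yl) aldol adduct | CC(C)(C)[Si](C)(C)OC[C@@]1(C)C[C@H](O[Si](c3ccccc3)(c3ccccc3)C(C)(C)C)C[C@]2(C)[C@@H](C(C)(C)O)C(=O)[C@H]12 | intermediate
15 | tertiary mesylate of 14 | CC(C)(C)[Si](C)(C)OC[C@@]1(C)C[C@H](O[Si](c3ccccc3)(c3ccccc3)C(C)(C)C)C[C@]2(C)[C@@H](C(C)(C)OS(C)(=O)=O)C(=O)[C@H]12 | intermediate
16 | 2-isopropylidenecyclobutanone | CC(C)(C)[Si](C)(C)OC[C@@]1(C)C[C@H](O[Si](c3ccccc3)(c3ccccc3)C(C)(C)C)C[C@]2(C)C(=C(C)C)C(=O)[C@H]12 | intermediate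
17 | tert-butyl bromoacetate | CC(C)(C)OC(=O)CBr | starting material
18 | potassium dienolate of 16 | CC(C)(C)[Si](C)(C)OC[C@@]1(C)C[C@H](O[Si](c3ccccc3)(c3ccccc3)C(C)(C)C)C[C@]2(C)C(C(C)=C)=C([O-])[C@H]12.[K+] | intermediate
19 | cyclobutanone with C9 isopropenyl (α) and CH2CO2tBu (β) | CC(C)(C)[Si](C)(C)OC[C@@]1(C)C[C@H](O[Si](c3ccccc3)(c3ccccc3)C(C)(C)C)C[C@]2(C)[C@](CC(=O)OC(C)(C)C)(C(C)=C)C(=O)[C@H]12 | intermediate
20 | 2-vinylcyclobutanol diol (C6 α-OH, C9 isopropenyl and CH2CH2OH) | CC(C)(C)[Si](C)(C)OC[C@@]1(C)C[C@H](O[Si](c3ccccc3)(c3ccccc3)C(C)(C)C)C[C@]2(C)[C@](CCO)(C(C)=C)[C@H](O)[C@H]12 | intermediate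
21 | ring-opened dipotassium species (C5 formyl; allyl anion on C10) | CC(C)(C)[Si](C)(C)OC[C@@]1(C)C[C@H](O[Si](c3ccccc3)(c3ccccc3)C(C)(C)C)C[C@](C)(C(CC[O-])=C(C)[CH2-])[C@@H]1C=O.[K+].[K+] | intermediate
22 | ring B diol (6β-OH, C12 OH, C8=C9) | CC(C)(C)[Si](C)(C)OC[C@@]1(C)C[C@H](O[Si](c3ccccc3)(c3ccccc3)C(C)(C)C)C[C@]2(C)C(CCO)=C(C)C[C@@H](O)[C@H]12 | intermediate
23 | C12 iodide with 6β-OH | CC(C)(C)[Si](C)(C)OC[C@@]1(C)C[C@H](O[Si](c3ccccc3)(c3ccccc3)C(C)(C)C)C[C@]2(C)C(CCI)=C(C)C[C@@H](O)[C@H]12 | intermediate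
24 | C12 iodide with C6 ketone | CC(C)(C)[Si](C)(C)OC[C@@]1(C)C[C@H](O[Si](c3ccccc3)(c3ccccc3)C(C)(C)C)C[C@]2(C)C(CCI)=C(C)CC(=O)[C@H]12 | intermediate
25 | 4-bromofuran-2(5H)-one | O=C1C=C(Br)CO1 | starting material
26 | alkylzinc iodide from 24 | CC(C)(C)[Si](C)(C)OC[C@@]1(C)C[C@H](O[Si](c3ccccc3)(c3ccccc3)C(C)(C)C)C[C@]2(C)C(CC[Zn]I)=C(C)CC(=O)[C@H]12 | intermediate
27 | butenolide with C6 ketone | CC(C)(C)[Si](C)(C)OC[C@@]1(C)C[C@H](O[Si](c3ccccc3)(c3ccccc3)C(C)(C)C)C[C@]2(C)C(CCC3=CC(=O)OC3)=C(C)CC(=O)[C@H]12 | intermediate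
28 | 6α-alcohol (C19 OTBS, C2 OTBDPS) | CC(C)(C)[Si](C)(C)OC[C@@]1(C)C[C@H](O[Si](c3ccccc3)(c3ccccc3)C(C)(C)C)C[C@]2(C)C(CCC3=CC(=O)OC3)=C(C)C[C@H](O)[C@H]12 | intermediate
29 | C19 alcohol (C2 OTBDPS) | OC[C@@]1(C)C[C@H](O[Si](c3ccccc3)(c3ccccc3)C(C)(C)C)C[C@]2(C)C(CCC3=CC(=O)OC3)=C(C)C[C@H](O)[C@H]12 | intermediate
30 | C19 acetate (C2 OTBDPS) | CC(=O)OC[C@@]1(C)C[C@H](O[Si](c3ccccc3)(c3ccccc3)C(C)(C)C)C[C@]2(C)C(CCC3=CC(=O)OC3)=C(C)C[C@H](O)[C@H]12 | intermediate
31 | CNP0201970.1 | CC(=O)OC[C@@]1(C)C[C@H](O)C[C@]2(C)C(CCC3=CC(=O)OC3)=C(C)C[C@H](O)[C@H]12 | target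

**Step count and risks**
Total step count: 21. Longest linear sequence: 21 steps (from 1; 17 and 25 are purchased).

Steps most likely to fail:

Step 3. β-Elimination of the silanol from the dione or the enone under aminocatalysis (leading toward m-cresol), or weak discrimination of the two enantiotopic acetonyl arms by the catalyst. Fallback, setting out from 3 and returning at 5: the dione is cyclized without asymmetric induction (piperidinium acetate, benzene, rt) to the racemic enone F1. Corey–Bakshi–Shibata reduction ((S)-Me-CBS, BH3·SMe2, THF, −20 °C) then reduces both enantiomers under reagent control. This should turn them into separable diastereomers: the trans (1R,5S)-allylic alcohol F2 and the cis (1R,5R)-allylic alcohol F3. F3 is discarded, and MnO2 oxidation of F2 in CH2Cl2 gives 5.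

Step 12. Alkylation of the dienolate at the γ-carbon C7 or at oxygen in place of the hindered C9, deprotonation at C5, or destruction of the bromo ester by the base. Fallback, setting out from 16 and returning at 22: the smaller and more reactive allyl bromide is used under thermodynamic conditions (KOtBu, tBuOH/THF) to give the C9 allyl ketone F4. NaBH4 in MeOH gives the cyclobutanol F5, and KH/18-crown-6 in THF effects the same ring enlargement to the ring B alcohol F6 carrying an allyl group on C9. Lemieux–Johnson cleavage of the terminal alkene (OsO4 cat., NMO; then NaIO4), which should spare the tetrasubstituted ring alkene, gives the C12 aldehyde F7, and NaBH4 reduces it to 22.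

Step 14. Proton transfer from C5–H to the allyl anion after the C6–C9 bond has broken, which would leave a ring-opened aldehyde in place of reclosure. Fallback, setting out from 19 and returning at 24: the ring enlargement is done at the ketone level and without base, by photochemical 1,3-acyl shift of the β,γ-unsaturated cyclobutanone (hν about 300 nm, benzene) to the cyclohex-3-enone ester F8. LiAlH4 then gives the diol F9 (6α-OH from convex-face attack), Appel iodination gives the iodide F10, and Dess–Martin oxidation gives 24.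

Further compounds
F1 | step 3 | racemic 5-[(tert-butyldiphenylsilyl)oxy]-3-methylcyclohex-2-en-1-one | CC1=CC(=O)CC(O[Si](c2ccccc2)(c2ccccc2)C(C)(C)C)C1
F2 | step 3 | (1R,5S)-5-[(tert-butyldiphenylsilyl)oxy]-3-methylcyclohex-2-en-1-ol (trans) | O[C@H]1C=C(C)C[C@H](O[Si](c2ccccc2)(c2ccccc2)C(C)(C)C)C1
F3 | step 3 | (1R,5R)-5-[(tert-butyldiphenylsilyl)oxy]-3-methylcyclohex-2-en-1-ol (cis) | O[C@H]1C=C(C)C[C@@H](O[Si](c2ccccc2)(c2ccccc2)C(C)(C)C)C1
F4 | step 12 | cyclobutanone with C9 isopropenyl and allyl | CC(C)(C)[Si](C)(C)OC[C@@]1(C)C[C@H](O[Si](c3ccccc3)(c3ccccc3)C(C)(C)C)C[C@]2(C)[C@](CC=C)(C(C)=C)C(=O)[C@H]12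
F5 | step 12 | cyclobutanol from F4 | CC(C)(C)[Si](C)(C)OC[C@@]1(C)C[C@H](O[Si](c3ccccc3)(c3ccccc3)C(C)(C)C)C[C@]2(C)[C@](CC=C)(C(C)=C)[C@H](O)[C@H]12
F6 | step 12 | ring B alcohol with C9 allyl (6β-OH) | CC(C)(C)[Si](C)(C)OC[C@@]1(C)C[C@H](O[Si](c3ccccc3)(c3ccccc3)C(C)(C)C)C[C@]2(C)C(CC=C)=C(C)C[C@@H](O)[C@H]12
F7 | step 12 | C12 aldehyde (6β-OH) | CC(C)(C)[Si](C)(C)OC[C@@]1(C)C[C@H](O[Si](c3ccccc3)(c3ccccc3)C(C)(C)C)C[C@]2(C)C(CC=O)=C(C)C[C@@H](O)[C@H]12
F8 | step 14 | ring B C6 ketone with CH2CO2tBu on C9 | CC(C)(C)[Si](C)(C)OC[C@@]1(C)C[C@H](O[Si](c3ccccc3)(c3ccccc3)C(C)(C)C)C[C@]2(C)C(CC(=O)OC(C)(C)C)=C(C)CC(=O)[C@H]12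
F9 | step 14 | ring B diol with 6α-OH | CC(C)(C)[Si](C)(C)OC[C@@]1(C)C[C@H](O[Si](c3ccccc3)(c3ccccc3)C(C)(C)C)C[C@]2(C)C(CCO)=C(C)C[C@H](O)[C@H]12
F10 | step 14 | C12 iodide with 6α-OH | CC(C)(C)[Si](C)(C)OC[C@@]1(C)C[C@H](O[Si](c3ccccc3)(c3ccccc3)C(C)(C)C)C[C@]2(C)C(CCI)=C(C)C[C@H](O)[C@H]12
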